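Numbering: ring B is C1(H2), C2(H–O), C3(H), C4(H2) and spiro C5; ring A is C5, C6 (bears C11H2–O), C7, C8, C9 and C10 (methyl). The plan cuts the C5–C10 bond. This bond links the quaternary spiro carbon to methyl-substituted C10 beside C6, a carbon that can exist as a ketone, so ring A is made by enlarging a five-membered carbinol ring. In a single operation NBS brominates C1 of a cyclopentenyl cyclopentanol while C10 shifts from C6 to C5, which creates the spiro[4.5]decan-6-one and fixes C5. The precursor is two enantiopure cyclopentanes joined by vinylmetal addition to a ketone; its C2 silyloxy group steers the bromine.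

Key step: step 10

Remark 1 (assumption on the chemistry): in step 7 the alkenyl arm of the enone is taken as the larger group, so the (S)-oxazaborolidine should give the (R)-alcohol.
Remark 2 (design of the precursor): the C8 and C9 oxygens are carried as tert-butyldimethylsilyl (TBS) ethers and the C2 oxygen as a triethylsilyl (TES) ether. The C9 oxygen lies cis to the cyclopentenyl group and a small, nucleophilic ether there could trap the bromonium ion; a bulky silyl ether is a poor nucleophile. TES can later be removed selectively, and the last step becomes a fluoride desilylation that the angelate and the α-methylene lactone tolerate.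
Remark 3: C12 and C13 are the lactone α-carbon and carbonyl carbon. Reagents whose carbon atoms stay in the target are numbered as starting materials; other reagents are given with SMILES on the reagent line. PMB = 4-methoxybenzyl.

Step 1
Reactants: 1 diethyl L-tartrate
Product: 2 diethyl (2R,3R)-2,3-bis(tert-butyldimethylsilyloxy)butanedioate
Conditions: TBSOTf (2.4 equiv), 2,6-lutidine, CH2Cl2, 0 °C → rt
Reagents that add atoms: tert-butyldimethylsilyl trifluoromethanesulfonate, CC(C)(C)[Si](C)(C)OS(=O)(=O)C(F)(F)F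
Why: Silylation of both secondary hydroxyls with the silyl triflate under lutidine buffering is a standard protection that leaves the two tartrate stereocentres untouched and installs the ethers that last until the final step.

Step 2
Reactants: 2 diethyl (2R,3R)-2,3-bis(tert-butyldimethylsilyloxy)butanedioate
Product: 3 (2S,3S)-2,3-bis(tert-butyldimethylsilyloxy)butane-1,4-diol
Conditions: i-Bu2AlH (5 equiv), CH2Cl2, −78 → 0 °C; aq. potassium sodium tartrate
Reagents that add atoms: none
Why: Hydride reduction of both esters gives the 1,4-diol, and the weakly basic aluminium alkoxides should not trigger 1,2-silyl migration to the primary oxygens.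

Step 3
Reactants: 3 (2S,3S)-2,3-bis(tert-butyldimethylsilyloxy)butane-1,4-diol
Product: 4 (2R,3R)-2,3-bis(tert-butyldimethylsilyloxy)-1,4-diiodobutane
Conditions: I2, PPh3, imidazole, CH2Cl2, 0 °C → rt
Reagents that add atoms: iodine, II
Why: Appel-type iodination converts both primary alcohols into iodides by SN2 displacement of the alkoxyphosphonium ions, without touching the secondary silyl ethers or the stereocentres.

Step 4
Reactants: 4 (2R,3R)-2,3-bis(tert-butyldimethylsilyloxy)-1,4-diiodobutane; 5 tosylmethyl isocyanide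
Product: 7 (3S,4S)-3,4-bis(tert-butyldimethylsilyloxy)cyclopentan-1-one, via tosyl isocyanide 6 (not isolated)
Conditions: NaH (2.3 equiv), DMSO/Et2O, rt; then aq. HCl (2 M), Et2O/THF, 0 °C → rt, short contact
Reagents that add atoms: tosylmethyl isocyanide (5), Cc1ccc(cc1)S(=O)(=O)C[N+]#[C-]; water, O
Why: van Leusen ketone synthesis, in which the TosMIC carbon is alkylated twice by the primary iodides (the second time by 5-exo-tet closure) and brief aqueous acid hydrolyses the geminal tosyl isocyanide to the C2-symmetric ketone, so TosMIC acts as a carbonyl dianion equivalent.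

Step 5
Reactants: 7 (3S,4S)-3,4-bis(tert-butyldimethylsilyloxy)cyclopentan-1-one; 8 iodomethane
Product: 10 (2S,3S,4S)-3,4-bis(tert-butyldimethylsilyloxy)-2-methylcyclopentan-1-one, via lithium enolate 9 (not isolated)
Conditions: LiN(i-Pr)2 (1.05 equiv), THF, −78 °C; MeI, DMPU, −78 → −40 °C
Reagents that add atoms: iodomethane (8), CI
Why: Kinetic enolate alkylation in which the two α-methylenes are homotopic, so only one regioisomer can form, and the methyl group enters anti to the neighbouring silyloxy group to give the 2,3-trans ketone (also the more stable epimer), low temperature and a fast electrophile being chosen to outrun β-elimination.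

Step 6
Reactants: 11 cyclopentane-1,3-dione
Product: 12 3-iodocyclopent-2-en-1-one
Conditions: PPh3, I2, Et3N, MeCN, rt → reflux
Reagents that add atoms: iodine, II
Why: The enol of the 1,3-dione is activated as an oxyphosphonium ion and iodide substitutes by addition–elimination, a known conversion of cyclic 1,3-diketones into β-iodo enones.

Step 7
Reactants: 12 3-iodocyclopent-2-en-1-one
Product: 13 (1R)-3-iodocyclopent-2-en-1-ol
Conditions: (S)-1-methyl-3,3-diphenyl-tetrahydro-1H,3H-pyrrolo[1,2-c][1,3,2]oxazaborole (0.2 equiv), BH3·SMe2, THF, −20 °C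
Reagents that add atoms: none
Why: Corey–Bakshi–Shibata reduction, in which the oxazaborolidine–borane complex binds the carbonyl anti to the larger alkenyl arm and delivers hydride to one face to set the carbinol centre as (R); any minor enantiomer becomes a separable diastereomer once joined to enantiopure 10.

Step 8
Reactants: 13 (1R)-3-iodocyclopent-2-en-1-ol
Product: 14 triethyl{[(1R)-3-iodocyclopent-2-en-1-yl]oxy}silane
Conditions: Et3SiCl, imidazole, CH2Cl2, 0 °C
Reagents that add atoms: chlorotriethylsilane, CC[Si](Cl)(CC)CC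
Why: Standard silylation of a secondary allylic alcohol; the triethylsilyl group is large enough to shield one alkene face in step 10 yet can be cleaved later by mild acid beside the TBS ethers.

Step 9
Reactants: 14 triethyl{[(1R)-3-iodocyclopent-2-en-1-yl]oxy}silane; 10 (2S,3S,4S)-3,4-bis(tert-butyldimethylsilyloxy)-2-methylcyclopentan-1-one
Product: 17 (1R,2S,3S,4S)-3,4-bis(tert-butyldimethylsilyloxy)-2-methyl-1-[(3R)-3-(triethylsilyloxy)cyclopent-1-en-1-yl]cyclopentan-1-ol, via vinyllithium 15 (not isolated), via organocerium 16 (not isolated)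
Conditions: t-BuLi (2.05 equiv), Et2O, −78 °C; CeCl3 (anhydrous), THF, −78 °C; then 10, −78 → −40 °C
Reagents that add atoms: none
Why: Iodine–lithium exchange followed by transmetalation to the less basic organocerium reagent (Imamoto conditions) suppresses enolisation of the α-branched ketone, and 1,2-addition should occur mainly anti to the α-methyl group; the new carbinol configuration is erased in step 10, so its ratio is not critical.

Step 10
Reactants: 17 (1R,2S,3S,4S)-3,4-bis(tert-butyldimethylsilyloxy)-2-methyl-1-[(3R)-3-(triethylsilyloxy)cyclopent-1-en-1-yl]cyclopentan-1-ol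
Product: 18 (1R,2R,5R,8S,9S,10R)-1-bromo-8,9-bis(tert-butyldimethylsilyloxy)-10-methyl-2-(triethylsilyloxy)spiro[4.5]decan-6-one
Conditions: NBS (1.15 equiv), propylene oxide, i-PrOH/CH2Cl2, −40 → 0 °C, dark
Reagents that add atoms: N-bromosuccinimide, O=C1CCC(=O)N1Br
Why: NBS forms a bromonium ion on the C1=C5 alkene from the face opposite the C2 triethylsilyloxy group, and as positive charge builds on tertiary C5 the antiperiplanar C6–C10 bond shifts to C5 while the carbinol oxygen becomes the C6 carbonyl; this is a halonium-triggered semipinacol rearrangement of an allylic tertiary alcohol, known for 1-(cycloalkenyl)cycloalkanols. Ring A is not closed by cyclisation but grows from five to six members through this 1,2-alkyl shift (ring expansion), which leaves it spiro-fused to ring B at C5. C5 is controlled by the C2 stereocentre, because bromine enters anti to the silyl ether and C10 adds anti to bromine with retention at C10; C1 (bromine trans to the C2 oxygen) is a passing stereocentre removed in step 11. The carbinol centre C6 is destroyed, so both C6 epimers of 17 should converge on 18. The step needs migration of C10 and not of C7, which rests on the higher migratory aptitude of the more substituted carbon, and it needs carbon migration to outrun capture of the cation by oxygen, which is why the cis-disposed C9 oxygen carries a bulky silyl group and propylene oxide removes HBr.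

Step 11
Reactants: 18 (1R,2R,5R,8S,9S,10R)-1-bromo-8,9-bis(tert-butyldimethylsilyloxy)-10-methyl-2-(triethylsilyloxy)spiro[4.5]decan-6-one
Product: 19 (2R,5R,8S,9S,10R)-8,9-bis(tert-butyldimethylsilyloxy)-10-methyl-2-(triethylsilyloxy)spiro[4.5]decan-6-one
Conditions: Bu3SnH (3 equiv, 0.5 M), Et3B (cat.), air, toluene, 0 °C → rt
Reagents that add atoms: none
Why: Radical chain dehalogenation, run at high tin hydride concentration and low temperature so that hydrogen transfer to the secondary C1 radical is faster than a 1,2-acyl shift towards C6 (Dowd–Beckwith pathway).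

Step 12
Reactants: 19 (2R,5R,8S,9S,10R)-8,9-bis(tert-butyldimethylsilyloxy)-10-methyl-2-(triethylsilyloxy)spiro[4.5]decan-6-one
Product: 21 (2R,5R,8S,9S,10R)-8,9-bis(tert-butyldimethylsilyloxy)-10-methyl-2-(triethylsilyloxy)spiro[4.5]dec-6-en-6-yl trifluoromethanesulfonate, via potassium enolate 20 (not isolated)
Conditions: KN(SiMe3)2, THF, −78 °C; PhNTf2, −78 → −20 °C
Reagents that add atoms: N-phenylbis(trifluoromethanesulfonimide), O=S(=O)(N(c1ccccc1)S(=O)(=O)C(F)(F)F)C(F)(F)F
Why: C5 is quaternary, so deprotonation can occur only at C7, and O-sulfonylation of the enolate gives the C6=C7 enol triflate; at −78 °C the equatorial C8 silyloxy group is poorly aligned for E1cB loss.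

Step 13
Reactants: 21 (2R,5R,8S,9S,10R)-8,9-bis(tert-butyldimethylsilyloxy)-10-methyl-2-(triethylsilyloxy)spiro[4.5]dec-6-en-6-yl trifluoromethanesulfonate; 22 carbon monoxide
Product: 23 methyl (2R,5R,8S,9S,10R)-8,9-bis(tert-butyldimethylsilyloxy)-10-methyl-2-(triethylsilyloxy)spiro[4.5]dec-6-ene-6-carboxylate
Conditions: Pd(PPh3)4 (10 mol%), CO (1 atm), MeOH, Et3N, DMF, 60 °C
Reagents that add atoms: carbon monoxide (22), [C-]#[O+]; methanol, CO
Why: Palladium-catalysed methoxycarbonylation (oxidative addition of the enol triflate to zerovalent palladium, CO insertion, methanolysis of the acylpalladium) installs C11 with the C6=C7 alkene fixed in place.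

Step 14
Reactants: 23 methyl (2R,5R,8S,9S,10R)-8,9-bis(tert-butyldimethylsilyloxy)-10-methyl-2-(triethylsilyloxy)spiro[4.5]dec-6-ene-6-carboxylate
Product: 24 [(2R,5R,8S,9S,10R)-8,9-bis(tert-butyldimethylsilyloxy)-10-methyl-2-(triethylsilyloxy)spiro[4.5]dec-6-en-6-yl]methanol
Conditions: i-Bu2AlH (2.5 equiv), CH2Cl2, −78 → −20 °C; aq. potassium sodium tartrate
Reagents that add atoms: none
Why: 1,2-Reduction of the α,β-unsaturated ester gives the primary allylic alcohol without touching the trisubstituted alkene or the silyl ethers.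

Step 15
Reactants: 24 [(2R,5R,8S,9S,10R)-8,9-bis(tert-butyldimethylsilyloxy)-10-methyl-2-(triethylsilyloxy)spiro[4.5]dec-6-en-6-yl]methanol
Product: 25 (2R,5R,8S,9S,10R)-8,9-bis(tert-butyldimethylsilyloxy)-6-[(4-methoxybenzyl)oxymethyl]-10-methyl-2-(triethylsilyloxy)spiro[4.5]dec-6-ene
Conditions: NaH, 4-MeOC6H4CH2Cl, Bu4NI (cat.), THF/DMF, 0 °C → rt
Reagents that add atoms: 4-methoxybenzyl chloride, COc1ccc(CCl)cc1
Why: Williamson etherification of the primary alkoxide gives a PMB ether that should survive the acid, oxidant, bases and hydride of steps 16–20 and can be removed oxidatively.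

Step 16
Reactants: 25 (2R,5R,8S,9S,10R)-8,9-bis(tert-butyldimethylsilyloxy)-6-[(4-methoxybenzyl)oxymethyl]-10-methyl-2-(triethylsilyloxy)spiro[4.5]dec-6-ene
Product: 26 (2R,5R,8S,9S,10R)-8,9-bis(tert-butyldimethylsilyloxy)-6-[(4-methoxybenzyl)oxymethyl]-10-methylspiro[4.5]dec-6-en-2-ol
Conditions: PPTS (cat.), MeOH/CH2Cl2, 0 °C → rt
Reagents that add atoms: none
Why: Acid-catalysed methanolysis cleaves the triethylsilyl ether much faster than the more hindered TBS ethers, so only the C2 hydroxyl is released.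

Step 17
Reactants: 26 (2R,5R,8S,9S,10R)-8,9-bis(tert-butyldimethylsilyloxy)-6-[(4-methoxybenzyl)oxymethyl]-10-methylspiro[4.5]dec-6-en-2-ol
Product: 27 (5R,8S,9S,10R)-8,9-bis(tert-butyldimethylsilyloxy)-6-[(4-methoxybenzyl)oxymethyl]-10-methylspiro[4.5]dec-6-en-2-one
Conditions: Dess–Martin periodinane, CH2Cl2, rt
Reagents that add atoms: none
Why: Dess–Martin oxidation of the secondary alcohol to the cyclopentanone; the C2 stereocentre has done its work in step 10 and is deliberately erased so that it can be reset with the opposite sense in step 19.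

Step 18
Reactants: 27 (5R,8S,9S,10R)-8,9-bis(tert-butyldimethylsilyloxy)-6-[(4-methoxybenzyl)oxymethyl]-10-methylspiro[4.5]dec-6-en-2-one; 28 ethyl bromoacetate
Product: 30 ethyl 2-[(3R,5R,8S,9S,10R)-8,9-bis(tert-butyldimethylsilyloxy)-6-[(4-methoxybenzyl)oxymethyl]-10-methyl-2-oxospiro[4.5]dec-6-en-3-yl]acetate, via lithium enolate 29 (not isolated)
Conditions: LiN(i-Pr)2 (1.1 equiv), THF, −78 °C; BrCH2CO2Et, DMPU, −78 → −40 °C
Reagents that add atoms: ethyl bromoacetate (28), CCOC(=O)CBr
Why: Kinetic enolate alkylation in which the amide base should remove a C3 proton in preference to the C1 protons flanked by the quaternary spiro centre, and the bromo ester should approach C3 from the ring B face on the side of the flat C6=C7 unit, away from C10 and its methyl group, to set C3 as (R); C3 stays epimerisable, so a minor epimer can be recycled with base.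

Step 19
Reactants: 30 ethyl 2-[(3R,5R,8S,9S,10R)-8,9-bis(tert-butyldimethylsilyloxy)-6-[(4-methoxybenzyl)oxymethyl]-10-methyl-2-oxospiro[4.5]dec-6-en-3-yl]acetate
Product: 32 (2R,3R,5R,8S,9S,10R)-8,9-bis(tert-butyldimethylsilyloxy)-6-[(4-methoxybenzyl)oxymethyl]-10-methylspiro[4.5]dec-6-ene bearing a cis-fused γ-lactone across C2 (ring oxygen) and C3 (CH2C=O), via lithium alkoxide 31 (not isolated)
Conditions: LiBH(s-Bu)3 (L-Selectride), THF, −78 → 0 °C; then H2O
Reagents that add atoms: none
Why: The bulky borohydride attacks the C2 carbonyl anti to the neighbouring C3 side chain, as is usual for 2-substituted cyclopentanones, and the resulting cis alkoxide closes onto the ethyl ester (5-exo-trig acyl substitution) to give the cis-fused lactone with C2 in the configuration of the target.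

Step 20
Reactants: 32 cis-fused γ-lactone (PMB ether, bis-TBS ether); 33 N,N-dimethylmethyleneiminium iodide (Eschenmoser's salt); 8 iodomethane
Product: 37 (2R,3R,5R,8S,9S,10R)-8,9-bis(tert-butyldimethylsilyloxy)-6-[(4-methoxybenzyl)oxymethyl]-10-methylspiro[4.5]dec-6-ene bearing a cis-fused α-methylene-γ-lactone across C2 (O) and C3 (C), via lactone enolate 34 (not isolated), via Mannich base 35 (not isolated), via ammonium iodide 36 (not isolated)
Conditions: LiN(i-Pr)2, THF, −78 °C; CH2=NMe2+ I−, −78 °C → rt; MeI, CH2Cl2/MeOH, rt; aq. NaHCO3, rt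
Reagents that add atoms: N,N-dimethylmethyleneiminium iodide (33), C=[N+](C)C.[I-]
Why: Eschenmoser α-methylenation, in which a Mannich reaction of the lactone enolate is followed by N-methylation and E1cB loss of trimethylamine, so the transient C12 stereocentre ends as an sp2 carbon.

Step 21
Reactants: 37 α-methylene lactone (PMB ether, bis-TBS ether)
Product: 38 (2R,3R,5R,8S,9S,10R)-8,9-bis(tert-butyldimethylsilyloxy)-6-(hydroxymethyl)-10-methylspiro[4.5]dec-6-ene bearing the cis-fused α-methylene-γ-lactone across C2 and C3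
Conditions: DDQ, CH2Cl2/pH 7 buffer, 0 °C
Reagents that add atoms: none
Why: Oxidative cleavage of the PMB ether (hydride abstraction to an oxocarbenium ion, then hydrolysis) frees the C11 hydroxyl under buffered conditions that leave the silyl ethers and the α-methylene lactone intact.

Step 22
Reactants: 38 primary allylic alcohol (bis-TBS ether); 39 angelic acid, (Z)-2-methylbut-2-enoic acid
Product: 41 [(2R,3R,5R,8S,9S,10R)-8,9-bis(tert-butyldimethylsilyloxy)-10-methylspiro[4.5]dec-6-en-6-yl]methyl (Z)-2-methylbut-2-enoate bearing the cis-fused α-methylene-γ-lactone across C2 and C3, via mixed anhydride 40 (not isolated)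
Conditions: angelic acid, 2,4,6-Cl3C6H2COCl, Et3N, toluene, rt; then 38, 70 °C
Reagents that add atoms: angelic acid (39), C/C=C(/C)C(=O)O
Why: Yamaguchi esterification, in which the mixed anhydride acylates the unhindered primary allylic alcohol, run without a nucleophilic catalyst and at moderate temperature to keep the (Z)-geometry of the angelate.

Step 23
Reactants: 41 bis-TBS ether of the target
Product: 42 target, [(2R,3R,5R,8S,9S,10R)-8,9-dihydroxy-10-methylspiro[4.5]dec-6-en-6-yl]methyl (Z)-2-methylbut-2-enoate bearing the cis-fused α-methylene-γ-lactone across C2 (O) and C3 (C)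
Conditions: HF·pyridine, pyridine/THF, 0 °C → rt
Reagents that add atoms: none
Why: Fluoride-mediated cleavage of the two secondary silyl ethers under buffered conditions that spare the angelate, the allylic ester and the α-methylene lactone delivers the diol without touching any stereocentre.

Compound list
1 | diethyl L-tartrate, diethyl (2R,3R)-2,3-dihydroxybutanedioate | CCOC(=O)[C@H](O)[C@@H](O)C(=O)OCC | starting material
2 | diethyl (2R,3R)-2,3-bis(tert-butyldimethylsilyloxy)butanedioate | CCOC(=O)[C@H](O[Si](C)(C)C(C)(C)C)[C@@H](O[Si](C)(C)C(C)(C)C)C(=O)OCC | intermediate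
3 | (2S,3S)-2,3-bis(tert-butyldimethylsilyloxy)butane-1,4-diol | OC[C@H](O[Si](C)(C)C(C)(C)C)[C@@H](O[Si](C)(C)C(C)(C)C)CO | intermediate
4 | (2R,3R)-2,3-bis(tert-butyldimethylsilyloxy)-1,4-diiodobutane | IC[C@H](O[Si](C)(C)C(C)(C)C)[C@@H](O[Si](C)(C)C(C)(C)C)CI | intermediate
5 | tosylmethyl isocyanide | Cc1ccc(cc1)S(=O)(=O)C[N+]#[C-] | starting material
6 | (3S,4S)-3,4-bis(tert-butyldimethylsilyloxy)-1-isocyano-1-tosylcyclopentane | [C-]#[N+]C1(C[C@H](O[Si](C)(C)C(C)(C)C)[C@@H](O[Si](C)(C)C(C)(C)C)C1)S(=O)(=O)c1ccc(C)cc1 | intermediate (not isolated)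
7 | (3S,4S)-3,4-bis(tert-butyldimethylsilyloxy)cyclopentan-1-one | O=C1C[C@H](O[Si](C)(C)C(C)(C)C)[C@@H](O[Si](C)(C)C(C)(C)C)C1 | intermediate
8 | iodomethane | CI | starting material
9 | lithium (3S,4S)-3,4-bis(tert-butyldimethylsilyloxy)cyclopent-1-en-1-olate | [Li]OC1=C[C@H](O[Si](C)(C)C(C)(C)C)[C@@H](O[Si](C)(C)C(C)(C)C)C1 | intermediate (not isolated)
10 | (2S,3S,4S)-3,4-bis(tert-butyldimethylsilyloxy)-2-methylcyclopentan-1-one (methyl trans to the neighbouring silyloxy group) | O=C1C[C@H](O[Si](C)(C)C(C)(C)C)[C@@H](O[Si](C)(C)C(C)(C)C)[C@@H]1C | intermediate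
11 | cyclopentane-1,3-dione | O=C1CCC(=O)C1 | starting material
12 | 3-iodocyclopent-2-en-1-one | O=C1C=C(I)CC1 | intermediate
13 | (1R)-3-iodocyclopent-2-en-1-ol | O[C@H]1C=C(I)CC1 | intermediate
14 | triethyl{[(1R)-3-iodocyclopent-2-en-1-yl]oxy}silane | CC[Si](CC)(CC)O[C@H]1C=C(I)CC1 | intermediate
15 | [(3R)-3-(triethylsilyloxy)cyclopent-1-en-1-yl]lithium | [Li]C1=C[C@H](O[Si](CC)(CC)CC)CC1 | intermediate (not isolated)
16 | dichloro[(3R)-3-(triethylsilyloxy)cyclopent-1-en-1-yl]cerium | Cl[Ce](Cl)C1=C[C@H](O[Si](CC)(CC)CC)CC1 | intermediate (not isolated)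
17 | (1R,2S,3S,4S)-3,4-bis(tert-butyldimethylsilyloxy)-2-methyl-1-[(3R)-3-(triethylsilyloxy)cyclopent-1-en-1-yl]cyclopentan-1-ol | CC[Si](CC)(CC)O[C@H]2C=C(CC2)[C@@]5(O)C[C@H](O[Si](C)(C)C(C)(C)C)[C@@H](O[Si](C)(C)C(C)(C)C)[C@@H]5C | intermediate (key-step precursor)
18 | (1R,2R,5R,8S,9S,10R)-1-bromo-8,9-bis(tert-butyldimethylsilyloxy)-10-methyl-2-(triethylsilyloxy)spiro[4.5]decan-6-one | CC[Si](CC)(CC)O[C@H]2[C@H](Br)[C@@]3(CC2)C(=O)C[C@H](O[Si](C)(C)C(C)(C)C)[C@@H](O[Si](C)(C)C(C)(C)C)[C@@H]3C | intermediate (key-step product)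
19 | (2R,5R,8S,9S,10R)-8,9-bis(tert-butyldimethylsilyloxy)-10-methyl-2-(triethylsilyloxy)spiro[4.5]decan-6-one | CC[Si](CC)(CC)O[C@H]2C[C@@]3(CC2)C(=O)C[C@H](O[Si](C)(C)C(C)(C)C)[C@@H](O[Si](C)(C)C(C)(C)C)[C@@H]3C | intermediate
20 | potassium C6–C7 enolate of 19 | CC[Si](CC)(CC)O[C@H]2C[C@@]3(CC2)C(O[K])=C[C@H](O[Si](C)(C)C(C)(C)C)[C@@H](O[Si](C)(C)C(C)(C)C)[C@@H]3C | intermediate (not isolated)
21 | (2R,5R,8S,9S,10R)-8,9-bis(tert-butyldimethylsilyloxy)-10-methyl-2-(triethylsilyloxy)spiro[4.5]dec-6-en-6-yl trifluoromethanesulfonate | CC[Si](CC)(CC)O[C@H]2C[C@@]3(CC2)C(OS(=O)(=O)C(F)(F)F)=C[C@H](O[Si](C)(C)C(C)(C)C)[C@@H](O[Si](C)(C)C(C)(C)C)[C@@H]3C | intermediate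
22 | carbon monoxide | [C-]#[O+] | starting material
23 | methyl (2R,5R,8S,9S,10R)-8,9-bis(tert-butyldimethylsilyloxy)-10-methyl-2-(triethylsilyloxy)spiro[4.5]dec-6-ene-6-carboxylate | CC[Si](CC)(CC)O[C@H]2C[C@@]3(CC2)C(C(=O)OC)=C[C@H](O[Si](C)(C)C(C)(C)C)[C@@H](O[Si](C)(C)C(C)(C)C)[C@@H]3C | intermediate
24 | [(2R,5R,8S,9S,10R)-8,9-bis(tert-butyldimethylsilyloxy)-10-methyl-2-(triethylsilyloxy)spiro[4.5]dec-6-en-6-yl]methanol | CC[Si](CC)(CC)O[C@H]2C[C@@]3(CC2)C(CO)=C[C@H](O[Si](C)(C)C(C)(C)C)[C@@H](O[Si](C)(C)C(C)(C)C)[C@@H]3C | intermediate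
25 | (2R,5R,8S,9S,10R)-8,9-bis(tert-butyldimethylsilyloxy)-6-[(4-methoxybenzyl)oxymethyl]-10-methyl-2-(triethylsilyloxy)spiro[4.5]dec-6-ene | CC[Si](CC)(CC)O[C@H]2C[C@@]3(CC2)C(COCc4ccc(OC)cc4)=C[C@H](O[Si](C)(C)C(C)(C)C)[C@@H](O[Si](C)(C)C(C)(C)C)[C@@H]3C | intermediate
26 | (2R,5R,8S,9S,10R)-8,9-bis(tert-butyldimethylsilyloxy)-6-[(4-methoxybenzyl)oxymethyl]-10-methylspiro[4.5]dec-6-en-2-ol | O[C@H]2C[C@@]3(CC2)C(COCc4ccc(OC)cc4)=C[C@H](O[Si](C)(C)C(C)(C)C)[C@@H](O[Si](C)(C)C(C)(C)C)[C@@H]3C | intermediate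
27 | (5R,8S,9S,10R)-8,9-bis(tert-butyldimethylsilyloxy)-6-[(4-methoxybenzyl)oxymethyl]-10-methylspiro[4.5]dec-6-en-2-one | O=C2C[C@@]3(CC2)C(COCc4ccc(OC)cc4)=C[C@H](O[Si](C)(C)C(C)(C)C)[C@@H](O[Si](C)(C)C(C)(C)C)[C@@H]3C | intermediate
28 | ethyl bromoacetate | CCOC(=O)CBr | starting material
29 | lithium C2–C3 enolate of 27 | [Li]OC2=CC[C@]3(C2)C(COCc4ccc(OC)cc4)=C[C@H](O[Si](C)(C)C(C)(C)C)[C@@H](O[Si](C)(C)C(C)(C)C)[C@@H]3C | intermediate (not isolated)
30 | ethyl 2-[(3R,5R,8S,9S,10R)-8,9-bis(tert-butyldimethylsilyloxy)-6-[(4-methoxybenzyl)oxymethyl]-10-methyl-2-oxospiro[4.5]dec-6-en-3-yl]acetate | O=C2C[C@@]3(C[C@@H]2CC(=O)OCC)C(COCc4ccc(OC)cc4)=C[C@H](O[Si](C)(C)C(C)(C)C)[C@@H](O[Si](C)(C)C(C)(C)C)[C@@H]3C | intermediate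
31 | lithium alkoxide of ethyl 2-[(2R,3R,5R,8S,9S,10R)-8,9-bis(tert-butyldimethylsilyloxy)-2-hydroxy-6-[(4-methoxybenzyl)oxymethyl]-10-methylspiro[4.5]dec-6-en-3-yl]acetate (2,3-cis) | [Li]O[C@@H]2C[C@@]3(C[C@@H]2CC(=O)OCC)C(COCc4ccc(OC)cc4)=C[C@H](O[Si](C)(C)C(C)(C)C)[C@@H](O[Si](C)(C)C(C)(C)C)[C@@H]3C | intermediate (not isolated)
32 | (2R,3R,5R,8S,9S,10R)-8,9-bis(tert-butyldimethylsilyloxy)-6-[(4-methoxybenzyl)oxymethyl]-10-methylspiro[4.5]dec-6-ene with cis-fused γ-lactone across C2 (O) and C3 (CH2C=O) | C1C(=O)O[C@@H]2C[C@@]3(C[C@H]12)C(COCc4ccc(OC)cc4)=C[C@H](O[Si](C)(C)C(C)(C)C)[C@@H](O[Si](C)(C)C(C)(C)C)[C@@H]3C | intermediate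
33 | N,N-dimethylmethyleneiminium iodide (Eschenmoser's salt) | C=[N+](C)C.[I-] | starting material
34 | lithium enolate of lactone 32 (C12=C13) | C1=C(O[Li])O[C@@H]2C[C@@]3(C[C@H]12)C(COCc4ccc(OC)cc4)=C[C@H](O[Si](C)(C)C(C)(C)C)[C@@H](O[Si](C)(C)C(C)(C)C)[C@@H]3C | intermediate (not isolated)
35 | lactone 32 carrying CH2NMe2 on C12 (C12 configuration not controlled) | CN(C)CC1C(=O)O[C@@H]2C[C@@]3(C[C@H]12)C(COCc4ccc(OC)cc4)=C[C@H](O[Si](C)(C)C(C)(C)C)[C@@H](O[Si](C)(C)C(C)(C)C)[C@@H]3C | intermediate (not isolated)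
36 | lactone 32 carrying CH2NMe3+ I− on C12 | C[N+](C)(C)CC1C(=O)O[C@@H]2C[C@@]3(C[C@H]12)C(COCc4ccc(OC)cc4)=C[C@H](O[Si](C)(C)C(C)(C)C)[C@@H](O[Si](C)(C)C(C)(C)C)[C@@H]3C.[I-] | intermediate (not isolated)
37 | (2R,3R,5R,8S,9S,10R)-8,9-bis(tert-butyldimethylsilyloxy)-6-[(4-methoxybenzyl)oxymethyl]-10-methylspiro[4.5]dec-6-ene with cis-fused α-methylene-γ-lactone across C2 (O) and C3 (C) | C=C1C(=O)O[C@@H]2C[C@@]3(C[C@H]12)C(COCc4ccc(OC)cc4)=C[C@H](O[Si](C)(C)C(C)(C)C)[C@@H](O[Si](C)(C)C(C)(C)C)[C@@H]3C | intermediate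
38 | (2R,3R,5R,8S,9S,10R)-8,9-bis(tert-butyldimethylsilyloxy)-6-(hydroxymethyl)-10-methylspiro[4.5]dec-6-ene with cis-fused α-methylene-γ-lactone across C2 and C3 | C=C1C(=O)O[C@@H]2C[C@@]3(C[C@H]12)C(CO)=C[C@H](O[Si](C)(C)C(C)(C)C)[C@@H](O[Si](C)(C)C(C)(C)C)[C@@H]3C | intermediate
39 | angelic acid, (Z)-2-methylbut-2-enoic acid | C/C=C(/C)C(=O)O | starting material
40 | (Z)-2-methylbut-2-enoic 2,4,6-trichlorobenzoic anhydride | C/C=C(/C)C(=O)OC(=O)c1c(Cl)cc(Cl)cc1Cl | intermediate (not isolated)
41 | [(2R,3R,5R,8S,9S,10R)-8,9-bis(tert-butyldimethylsilyloxy)-10-methylspiro[4.5]dec-6-en-6-yl]methyl (Z)-2-methylbut-2-enoate with cis-fused α-methylene-γ-lactone across C2 and C3 | C=C1C(=O)O[C@@H]2C[C@@]3(C[C@H]12)C(COC(=O)/C(C)=C\C)=C[C@H](O[Si](C)(C)C(C)(C)C)[C@@H](O[Si](C)(C)C(C)(C)C)[C@@H]3C | intermediate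
42 | [(2R,3R,5R,8S,9S,10R)-8,9-dihydroxy-10-methylspiro[4.5]dec-6-en-6-yl]methyl (Z)-2-methylbut-2-enoate with cis-fused α-methylene-γ-lactone across C2 (O) and C3 (C) | C=C1C(=O)O[C@@H]2C[C@@]3(C[C@H]12)C(COC(=O)/C(C)=C\C)=C[C@H](O)[C@@H](O)[C@@H]3C | target

Total step count: 23 steps. Longest linear sequence: 20 steps (steps 1–5, then 9–23); steps 6–8 make the second branch.

Steps most likely to fail

1. Step 10 (key step). What may go wrong: migration of the C7 methylene in place of C10, capture of the bromonium ion by a neighbouring oxygen in place of carbon migration, or bromine delivery to the alkene face syn to the C2 silyl ether. Fallback (epoxide-based semipinacol, with a different electrophile and a different intermediate): starting from 17, epoxidation with 3-chloroperbenzoic acid (NaHCO3, CH2Cl2, 0 °C) should occur anti to the triethylsilyloxy group and give the 2,3-epoxy alcohol F1. BF3·OEt2 in CH2Cl2 at −78 °C should then open the epoxide at tertiary C5 with anti migration of C10 to give the β-hydroxy ketone F2, which has a C1 hydroxyl where 18 has bromine. Acylation with 1,1′-thiocarbonyldiimidazole gives the imidazolyl thiocarbonate F3, and Barton–McCombie deoxygenation (Bu3SnH, AIBN, toluene, 80 °C) returns to the route at 19.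

2. Step 18. What may go wrong: enolisation towards C1 in place of C3, or approach of the electrophile to the wrong face of the enolate, which after step 19 would place the lactone on the wrong face of ring B. Fallback (the C3–C12 bond is made by intramolecular C–H insertion from the C2 oxygen, so the ring fusion is cis by construction and its face is set by an SN2 inversion): starting from 26, Mitsunobu esterification with diethylphosphonoacetic acid (PPh3, diisopropyl azodicarboxylate, THF) gives the C2-inverted phosphonoacetate F4. Diazo transfer (4-acetamidobenzenesulfonyl azide, DBU, MeCN) gives the diazo ester F5. Rh2(OAc)4 in CH2Cl2 should insert the carbenoid into the C3–H bond cis to the ester oxygen, forming the five-membered ring of the α-phosphono lactone F6. Horner–Wadsworth–Emmons reaction with aqueous formaldehyde and K2CO3 rejoins the route at 37, bypassing steps 17–20.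

3. Step 5. What may go wrong: β-elimination of silyloxide from the enolate before it is methylated, and over-methylation through proton exchange. Fallback (no free enolate): starting from 7, soft enolisation with trimethylsilyl triflate and Et3N (CH2Cl2, 0 °C) gives the silyl enol ether F7. Simmons–Smith cyclopropanation (Et2Zn, CH2I2, CH2Cl2, 0 °C), anti to the neighbouring silyloxy group, gives the siloxycyclopropane F8. Acid-catalysed opening of the cyclopropanol (p-toluenesulfonic acid, catalytic, MeOH/CH2Cl2, 0 °C) cleaves the bond between the oxygen-bearing carbon and the CH2 group and returns to the route at 10.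

Further compounds
F1 | step 10 | 17 with the cyclopentene converted into its C1–C5 epoxide, epoxide oxygen anti to the triethylsilyloxy group | CC[Si](CC)(CC)O[C@H]2[C@@H]3O[C@@]3(CC2)[C@@]5(O)C[C@H](O[Si](C)(C)C(C)(C)C)[C@@H](O[Si](C)(C)C(C)(C)C)[C@@H]5C
F2 | step 10 | (1R,2R,5S,8S,9S,10R)-8,9-bis(tert-butyldimethylsilyloxy)-1-hydroxy-10-methyl-2-(triethylsilyloxy)spiro[4.5]decan-6-one (C1 hydroxyl trans to the C2 oxygen) | CC[Si](CC)(CC)O[C@H]2[C@H](O)[C@@]3(CC2)C(=O)C[C@H](O[Si](C)(C)C(C)(C)C)[C@@H](O[Si](C)(C)C(C)(C)C)[C@@H]3C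
F3 | step 10 | O-(imidazol-1-ylthiocarbonyl) derivative of F2 at the C1 oxygen | CC[Si](CC)(CC)O[C@H]2[C@H](OC(=S)n4ccnc4)[C@@]3(CC2)C(=O)C[C@H](O[Si](C)(C)C(C)(C)C)[C@@H](O[Si](C)(C)C(C)(C)C)[C@@H]3C
F4 | step 18 | (2S,5R,8S,9S,10R)-8,9-bis(tert-butyldimethylsilyloxy)-6-[(4-methoxybenzyl)oxymethyl]-10-methylspiro[4.5]dec-6-en-2-yl 2-(diethoxyphosphoryl)acetate (C2 inverted relative to 26) | CCOP(=O)(OCC)CC(=O)O[C@@H]2C[C@@]3(CC2)C(COCc4ccc(OC)cc4)=C[C@H](O[Si](C)(C)C(C)(C)C)[C@@H](O[Si](C)(C)C(C)(C)C)[C@@H]3C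
F5 | step 18 | 2-diazo-2-(diethoxyphosphoryl)acetate corresponding to F4 | CCOP(=O)(OCC)C(=[N+]=[N-])C(=O)O[C@@H]2C[C@@]3(CC2)C(COCc4ccc(OC)cc4)=C[C@H](O[Si](C)(C)C(C)(C)C)[C@@H](O[Si](C)(C)C(C)(C)C)[C@@H]3C
F6 | step 18 | lactone 32 carrying a diethoxyphosphoryl group on C12 (C12 configuration not controlled) | CCOP(=O)(OCC)C1C(=O)O[C@@H]2C[C@@]3(C[C@H]12)C(COCc4ccc(OC)cc4)=C[C@H](O[Si](C)(C)C(C)(C)C)[C@@H](O[Si](C)(C)C(C)(C)C)[C@@H]3C
F7 | step 5 | (3S,4S)-3,4-bis(tert-butyldimethylsilyloxy)-1-(trimethylsilyloxy)cyclopent-1-ene | C[Si](C)(C)OC1=C[C@H](O[Si](C)(C)C(C)(C)C)[C@@H](O[Si](C)(C)C(C)(C)C)C1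
F8 | step 5 | 2,3-bis(tert-butyldimethylsilyloxy)-5-(trimethylsilyloxy)bicyclo[3.1.0]hexane, cyclopropane CH2 anti to the neighbouring silyloxy group | C[Si](C)(C)O[C@]12C[C@H]1[C@H](O[Si](C)(C)C(C)(C)C)[C@@H](O[Si](C)(C)C(C)(C)C)C2
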